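The route closes the δ-lactone ring (O1, C2–C6) through the C5–C6 bond on a small fragment, before the side chain is attached. C6, the ring carbon that bears both the lactone oxygen and the isopropenyl group, is at once α-acyloxy and allylic, so every isomer of the adduct of but-3-enoyl bromide and methacrolein gives the same planar radical. A chiral nickel hydride catalyst adds to the terminal vinyl group (future C4–C5) and couples C5 with that radical: one stereoconvergent operation closes the ring and sets (R)-C6. A Z-enol triflate at C3 then takes up the aryl-terpenoid chain by B-alkyl Suzuki coupling, and cerium(IV) unveils the quinone.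

Key step: step 2

Assumption: the sense of induction of the nickel/bis(oxazoline) catalyst in the new cyclisation cannot be derived from intermolecular precedent; the ligand antipode that gives (R)-6, as shown by a first run, is the one used.

Step 1
Reactants: 1 but-3-enoic acid
Product: 2 but-3-enoyl bromide
Conditions: (COBr)2 (1.1 equiv), DMF (cat.), CH2Cl2, 0 °C; volatiles removed cold, used at once
Reagents that add atoms: oxalyl bromide, O=C(Br)C(=O)Br
Why: Acyl bromide formation through the Vilsmeier-type bromoiminium intermediate is fast at 0 °C, and the cold, base-free conditions should leave the β,γ-double bond unconjugated.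

Step 2
Reactants: 2 but-3-enoyl bromide; 3 methacrolein (2-methylprop-2-enal)
Product: 6 (6R)-6-(prop-1-en-2-yl)oxan-2-one, via racemic 1-bromo-2-methylallyl but-3-enoate 4 (not isolated), via 3-bromo-2-methylprop-1-enyl but-3-enoate 5 (not isolated)
Conditions: (i) ZnBr2 (2 mol %), CH2Cl2, −20 → 0 °C, then evaporation; (ii) slow addition to NiBr2·glyme (10 mol %), the appropriate enantiomer of iPr-BOX [2,2′-(propane-2,2-diyl)bis(4-isopropyl-4,5-dihydrooxazole), 12 mol %], (EtO)3SiH (2 equiv), KF (2.5 equiv), DMA/THF, 0 °C, 0.01 M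
Reagents that add atoms: none
Why: Proposed new method: Ni–H, formed from NiBr2/L*, the silane and fluoride, should add anti-Markovnikov to the terminal C=C of the butenoyl group to give a primary alkyl–Ni at the future C5, while bromine-atom abstraction from either 4 or 5 gives the same planar 1-acyloxy-2-methylallyl radical, which is captured at nickel through its oxygen-bearing carbon and reductively eliminated. The closest known reaction type is the Ni/bis(oxazoline)-catalysed enantioconvergent coupling of racemic 1-bromoalkyl esters (made in situ from an aldehyde and an acyl bromide) with alkyl–Ni species generated from terminal olefins and a hydrosilane, together with Ni-catalysed enantioconvergent alkylation of racemic allylic halides; new here are the intramolecular mode and the enal-derived, allylic electrophile. The six-membered lactone closes by C(sp3)–C(sp3) reductive elimination from a seven-membered alkyl–Ni(III)–alkyl metallacycle, that is a 6-exo bond formation at the acyloxy terminus of the allyl unit. The new stereocentre C6 is set under catalyst control by the chiral bis(oxazoline) on nickel, independently of the constitution, geometry or configuration of the bromide. The step needs anti-Markovnikov Ni–H insertion (monosubstituted alkene, hindered ligand), bond formation at the acyloxy-bearing and not the CH2 terminus of the allyl radical (six- against eight-membered ring) and cyclisation over oligomerisation (slow addition, high dilution), and the mild fluoride activation at 0 °C should leave the β,γ-alkene unconjugated.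

Step 3
Reactants: 6 (6R)-6-(prop-1-en-2-yl)oxan-2-one
Product: 8 [(Z)-[(6R)-2-oxo-6-(prop-1-en-2-yl)oxan-3-ylidene]methyl] trifluoromethanesulfonate, via lithium enolate of the 3-formyl lactone 7 (not isolated)
Conditions: LDA (1.1 equiv), THF, −78 °C; HCO2CH2CF3, −78 → −40 °C; then PhNTf2, −78 °C → rt
Reagents that add atoms: 2,2,2-trifluoroethyl formate, O=COCC(F)(F)F; N-phenylbis(trifluoromethanesulfonimide), O=S(=O)(N(c1ccccc1)S(=O)(=O)C(F)(F)F)C(F)(F)F
Why: Claisen-type C-formylation of the lactone enolate gives the lithium chelate of the 3-formyl lactone, whose enolate oxygen is held syn to the ring carbonyl, so O-triflation (enol triflate formation) should give the Z isomer; C6 is not touched.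

Step 4
Reactants: 9 4-methoxy-2-methylphenol
Product: 10 2-bromo-4-methoxy-6-methylphenol
Conditions: NBS (1.0 equiv), i-Pr2NH (10 mol %), CH2Cl2, 0 °C
Reagents that add atoms: N-bromosuccinimide, O=C1CCC(=O)N1Br
Why: Amine-catalysed electrophilic aromatic bromination is directed ortho to the free hydroxyl, and only one ortho position is open because the para position carries the methoxy group.

Step 5
Reactants: 10 2-bromo-4-methoxy-6-methylphenol
Product: 11 1-bromo-2,5-dimethoxy-3-methylbenzene
Conditions: MeI, K2CO3, acetone, reflux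
Reagents that add atoms: iodomethane, CI
Why: Williamson ether synthesis of the phenoxide with iodomethane.

Step 6
Reactants: 11 1-bromo-2,5-dimethoxy-3-methylbenzene; 12 geranyl bromide [(2E)-1-bromo-3,7-dimethylocta-2,6-diene]
Product: 14 1-[(2E)-3,7-dimethylocta-2,6-dien-1-yl]-2,5-dimethoxy-3-methylbenzene, via (2,5-dimethoxy-3-methylphenyl)lithium 13 (not isolated)
Conditions: n-BuLi (1.05 equiv), THF, −78 °C; CuBr·SMe2 (cat.), then 12, −78 → 0 °C
Reagents that add atoms: none
Why: Bromine–lithium exchange gives the aryllithium, and copper-catalysed SN2 allylic substitution of the primary allylic bromide should occur at the α-carbon with retention of the E-alkene.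

Step 7
Reactants: 14 1-[(2E)-3,7-dimethylocta-2,6-dien-1-yl]-2,5-dimethoxy-3-methylbenzene
Product: 16 (2E,6E)-8-(2,5-dimethoxy-3-methylphenyl)-2,6-dimethylocta-2,6-dienal, via allylic alcohol 15 (not isolated)
Conditions: SeO2 (cat.), t-BuOOH, salicylic acid (cat.), CH2Cl2, rt; filtration, then MnO2, CH2Cl2, rt
Reagents that add atoms: selenium dioxide, O=[Se]=O; tert-butyl hydroperoxide, CC(C)(C)OO (terminal oxidant that regenerates it)
Why: Riley allylic oxidation (ene reaction, then [2,3]-shift) should select the E-methyl group of the terminal trisubstituted alkene, and MnO2 takes the allylic alcohol portion of the mixture on to the E-enal.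

Step 8
Reactants: 16 (2E,6E)-8-(2,5-dimethoxy-3-methylphenyl)-2,6-dimethylocta-2,6-dienal
Product: 17 1-[(2E,6E)-3,7-dimethylnona-2,6,8-trien-1-yl]-2,5-dimethoxy-3-methylbenzene
Conditions: Ph3PCH3Br, KOt-Bu, THF, 0 °C → rt
Reagents that add atoms: methyltriphenylphosphonium bromide, C[P+](c1ccccc1)(c1ccccc1)c1ccccc1.[Br-]
Why: Wittig methylenation of the aldehyde with the non-stabilised ylide leaves the trisubstituted E-alkenes unchanged.

Step 9
Reactants: 17 1-[(2E,6E)-3,7-dimethylnona-2,6,8-trien-1-yl]-2,5-dimethoxy-3-methylbenzene; 8 [(Z)-[(6R)-2-oxo-6-(prop-1-en-2-yl)oxan-3-ylidene]methyl] trifluoromethanesulfonate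
Product: 19 (3Z,6R)-3-[(4E,8E)-10-(2,5-dimethoxy-3-methylphenyl)-4,8-dimethyldeca-4,8-dien-1-ylidene]-6-(prop-1-en-2-yl)oxan-2-one, via B-alkyl-9-borabicyclononane 18 (not isolated)
Conditions: 9-BBN-H (1.0 equiv to 17), THF, 0 °C → rt until no B–H remains; then 8, PdCl2(dppf) (5 mol %), AsPh3, Cs2CO3, DMF/H2O, rt, short reaction time
Reagents that add atoms: none
Why: Anti-Markovnikov hydroboration by 9-BBN is selective for the only monosubstituted alkene, and the B-alkyl Suzuki–Miyaura coupling of the primary alkylborane with the enol triflate proceeds with retention at the sp2 carbon, so the chain should end up cis to the lactone carbonyl (Z).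

Step 10
Reactants: 19 (3Z,6R)-3-[(4E,8E)-10-(2,5-dimethoxy-3-methylphenyl)-4,8-dimethyldeca-4,8-dien-1-ylidene]-6-(prop-1-en-2-yl)oxan-2-one
Product: 20 (3Z,6R)-3-[(4E,8E)-4,8-dimethyl-10-(5-methyl-3,6-dioxocyclohexa-1,4-dien-1-yl)deca-4,8-dien-1-ylidene]-6-(prop-1-en-2-yl)oxan-2-one
Conditions: (NH4)2Ce(NO3)6 (2.5 equiv), MeCN/H2O, 0 °C
Reagents that add atoms: water, O
Why: Oxidative demethylation of the 1,4-dimethoxyarene by cerium(IV), through the arene radical cation and attack of water, should give the para-quinone without touching the alkenes or the stereocentre.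

Compound list
1 | but-3-enoic acid | C=CCC(=O)O | starting material
2 | but-3-enoyl bromide | C=CCC(=O)Br | intermediate
3 | methacrolein (2-methylprop-2-enal) | C=C(C)C=O | starting material
4 | rac-1-bromo-2-methylprop-2-en-1-yl but-3-enoate | C=CCC(=O)OC(Br)C(C)=C | intermediate
5 | 3-bromo-2-methylprop-1-en-1-yl but-3-enoate (E/Z mixture) | C=CCC(=O)OC=C(C)CBr | intermediate
6 | (6R)-6-(prop-1-en-2-yl)oxan-2-one | C=C(C)[C@H]1CCCC(=O)O1 | intermediate
7 | lithium (Z)-[(6R)-2-oxo-6-(prop-1-en-2-yl)oxan-3-ylidene]methanolate | C=C(C)[C@H]1CC/C(=C/[O-])C(=O)O1.[Li+] | intermediate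
8 | [(Z)-[(6R)-2-oxo-6-(prop-1-en-2-yl)oxan-3-ylidene]methyl] trifluoromethanesulfonate | C=C(C)[C@H]1CC/C(=C/OS(=O)(=O)C(F)(F)F)C(=O)O1 | intermediate
9 | 4-methoxy-2-methylphenol | COc1ccc(O)c(C)c1 | starting material
10 | 2-bromo-4-methoxy-6-methylphenol | Brc1cc(OC)cc(C)c1O | intermediate
11 | 1-bromo-2,5-dimethoxy-3-methylbenzene | Brc1cc(OC)cc(C)c1OC | intermediate
12 | geranyl bromide, (2E)-1-bromo-3,7-dimethylocta-2,6-diene | CC(C)=CCC/C(C)=C/CBr | starting material
13 | (2,5-dimethoxy-3-methylphenyl)lithium | [Li]c1cc(OC)cc(C)c1OC | intermediate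
14 | 1-[(2E)-3,7-dimethylocta-2,6-dien-1-yl]-2,5-dimethoxy-3-methylbenzene | CC(C)=CCC/C(C)=C/Cc1cc(OC)cc(C)c1OC | intermediate
15 | (2E,6E)-8-(2,5-dimethoxy-3-methylphenyl)-2,6-dimethylocta-2,6-dien-1-ol | OC/C(C)=C/CC/C(C)=C/Cc1cc(OC)cc(C)c1OC | intermediate
16 | (2E,6E)-8-(2,5-dimethoxy-3-methylphenyl)-2,6-dimethylocta-2,6-dienal | O=C/C(C)=C/CC/C(C)=C/Cc1cc(OC)cc(C)c1OC | intermediate
17 | 1-[(2E,6E)-3,7-dimethylnona-2,6,8-trien-1-yl]-2,5-dimethoxy-3-methylbenzene | C=C/C(C)=C/CC/C(C)=C/Cc1cc(OC)cc(C)c1OC | intermediate
18 | 9-[(3E,7E)-9-(2,5-dimethoxy-3-methylphenyl)-3,7-dimethylnona-3,7-dien-1-yl]-9-borabicyclo[3.3.1]nonane | B1(CC/C(C)=C/CC/C(C)=C/Cc2cc(OC)cc(C)c2OC)C3CCCC1CCC3 | intermediate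
19 | (3Z,6R)-3-[(4E,8E)-10-(2,5-dimethoxy-3-methylphenyl)-4,8-dimethyldeca-4,8-dien-1-ylidene]-6-(prop-1-en-2-yl)oxan-2-one | C=C(C)[C@H]1CC/C(=C/CC/C(C)=C/CC/C(C)=C/Cc2cc(OC)cc(C)c2OC)C(=O)O1 | intermediate
20 | (3Z,6R)-3-[(4E,8E)-4,8-dimethyl-10-(5-methyl-3,6-dioxocyclohexa-1,4-dien-1-yl)deca-4,8-dien-1-ylidene]-6-(prop-1-en-2-yl)oxan-2-one | C=C(C)[C@H]1CC/C(=C/CC/C(C)=C/CC/C(C)=C/CC2=CC(=O)C=C(C)C2=O)C(=O)O1 | target

Total step count: 10.
Longest linear sequence: 7 steps (9 → 20 through steps 4–10). The lactone branch (steps 1–3) joins at step 9.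

Steps most likely to fail

Step 2 (proposed new method). The cyclisation may fail through poor enantioface control at C6, through conjugation of the β,γ-alkene before Ni–H insertion, through Markovnikov insertion leading to a five-membered ring, or through oligomerisation in place of ring closure. The fallback uses known chemistry, sets out from 3 and comes back at 6. Ethyl 4-iodobutanoate is converted with diethylzinc (cat. CuI) into bis(4-ethoxy-4-oxobutyl)zinc F1. F1 is added to methacrolein 3 in toluene at −20 °C with Ti(Oi-Pr)4 and (1S,2S)-N,N′-bis(trifluoromethylsulfonyl)cyclohexane-1,2-diamine (8 mol %), a ligand-accelerated enantioselective dialkylzinc addition. The (1S,2S)-antipode is taken because the (1R,2R)-ligand is the one that leads to (S)-carbinols with aryl and alkenyl aldehydes, and the priority order OH > isopropenyl > alkyl maps directly onto that case. The addition should give ethyl (5R)-5-hydroxy-6-methylhept-6-enoate F2, which is lactonised with catalytic p-TsOH in toluene to 6. In this fallback the C5–C6 bond is made between two molecules and the ring is closed at oxygen.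

Step 9. Pd(0) may ionise the allylic C6–O bond of the lactone, with erosion of configuration or elimination. The β-triflyloxy enoate may also suffer addition–elimination or hydrolysis under the basic aqueous conditions, and the alkylborane may undergo protodeboronation. The fallback avoids palladium and the aqueous base; it sets out from 18 and comes back at 19. The borane 18 is oxidised (NaBO3·4H2O, THF/H2O) to (3E,7E)-9-(2,5-dimethoxy-3-methylphenyl)-3,7-dimethylnona-3,7-dien-1-ol F3. An Appel reaction (CBr4, PPh3, CH2Cl2, 0 °C) gives the bromide 1-[(2E,6E)-9-bromo-3,7-dimethylnona-2,6-dien-1-yl]-2,5-dimethoxy-3-methylbenzene F4. Magnesium in THF gives the Grignard reagent [(3E,7E)-9-(2,5-dimethoxy-3-methylphenyl)-3,7-dimethylnona-3,7-dien-1-yl]magnesium bromide F5. F5 is coupled with the enol triflate 8 under iron catalysis (Fe(acac)3 5 mol %, THF/NMP, −30 °C, minutes), a stereoretentive sp2–sp3 coupling that is faster than addition to the lactone carbonyl, to give 19.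

Step 3. Geometric control may be lost when the enolate is O-sulfonylated in the same flask (Z/E mixture), and the lactone may be opened by trifluoroethoxide. The fallback sets the geometry in a separate, reagent-controlled step and uses a less labile electrophile; it sets out from 6 and comes back at 19. Formylation as before (LDA, then trifluoroethyl formate) and acidic work-up give the isolated enol (3Z,6R)-3-(hydroxymethylidene)-6-(prop-1-en-2-yl)oxan-2-one F6. Z-selective enol tosylation under lithium-chelate conditions (TsCl, N-methylimidazole, LiOH, CH2Cl2, 0 °C) gives [(Z)-[(6R)-2-oxo-6-(prop-1-en-2-yl)oxan-3-ylidene]methyl] 4-methylbenzenesulfonate F7, from which any E isomer is removed by chromatography. F7 is coupled with the borane 18 (Pd(OAc)2, SPhos, K3PO4, THF/H2O) to give 19.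

Further compounds
F1 | step 2 | bis(4-ethoxy-4-oxobutyl)zinc | CCOC(=O)CCC[Zn]CCCC(=O)OCC
F2 | step 2 | ethyl (5R)-5-hydroxy-6-methylhept-6-enoate | C=C(C)[C@H](O)CCCC(=O)OCC
F3 | step 9 | (3E,7E)-9-(2,5-dimethoxy-3-methylphenyl)-3,7-dimethylnona-3,7-dien-1-ol | OCC/C(C)=C/CC/C(C)=C/Cc1cc(OC)cc(C)c1OC
F4 | step 9 | 1-[(2E,6E)-9-bromo-3,7-dimethylnona-2,6-dien-1-yl]-2,5-dimethoxy-3-methylbenzene | BrCC/C(C)=C/CC/C(C)=C/Cc1cc(OC)cc(C)c1OC
F5 | step 9 | [(3E,7E)-9-(2,5-dimethoxy-3-methylphenyl)-3,7-dimethylnona-3,7-dien-1-yl]magnesium bromide | Br[Mg]CC/C(C)=C/CC/C(C)=C/Cc1cc(OC)cc(C)c1OC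
F6 | step 3 | (3Z,6R)-3-(hydroxymethylidene)-6-(prop-1-en-2-yl)oxan-2-one | C=C(C)[C@H]1CC/C(=C/O)C(=O)O1
F7 | step 3 | [(Z)-[(6R)-2-oxo-6-(prop-1-en-2-yl)oxan-3-ylidene]methyl] 4-methylbenzenesulfonate | C=C(C)[C@H]1CC/C(=C/OS(=O)(=O)c2ccc(C)cc2)C(=O)O1
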